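## Structural features

Lespeflorin B1 is a 2,3-trans-dihydroflavonol: a chroman-4-one (aromatic ring A fused to the dihydropyranone ring C through C4a–C8a) that carries the aryl ring B on C2. The two stereocentres, C2 (R) and C3 (R), are adjacent; C3 bears a free hydroxyl and lies α to the C4 ketone, C2 is a benzylic carbon bound to the ring oxygen O1, and the two hydrogens are anti. Ring A has a hydroxyl at C7 with a 3-methylbut-2-enyl (prenyl) group next to it at C6 and hydrogen at C5 and C8; ring B shows the same ortho pair (4'-OH, 3'-prenyl). The fragile elements are several:
- the two trisubstituted alkenes (no hydrogenolysis, no strong acid that would close chromans onto the neighbouring phenols, no unselective oxidant);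
- the C3–H, which epimerises through the enolate;
- the β-aryloxy ketone, which can open by E1cB to a chalcone;
- the O1–C2 bond, which ionises to a quinone methide once the 4'-hydroxyl is free;
- the easy dehydrogenation to the flavonol.

The real difficulty is absolute and relative control of two contiguous, individually labile centres without ever letting both equilibrate at the same time, with two ortho-prenylphenol units on board. The key step exploits the array C4(=O)–C3(O)–C2(O), an aldol retron: C2 (with ring B) is an aldehyde carbon, C3 is the α-carbon of an aryl ketone whose aryl group is ring A, and the C3 oxygen can arrive as a separate alcohol, so that C3–O and C2–C3 are made in one event and O1–C8a is left for a later closure of ring C.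

## Logic of the disconnections

**16 back to 15 and 14.** Only protecting-group bonds are cut: the two phenolic O–CH2OCH3 bonds (leading to 15) and the benzylic C–O bond of the ether on the C3 oxygen (leading to 14). The phenols must stay capped to the end because a free ortho-prenylphenol is oxidised by DDQ and a free 4'-phenoxide would open the quinone-methide path to C2 epimerisation under base. An alkyl acetal survives base, zerovalent palladium, the carbene step and DDQ and leaves in dilute acid. Nothing is gained in skeleton, but the order is fixed: the benzyl-type ether goes first by oxidation (14 to 15), the acetals last (15 to 16), with acid dilute enough to spare the prenyl groups.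

**14 back to 13.** The bond cut is O1–C8a, an aryl ether bond ortho to the C4 carbonyl. In the forward sense it forms by intramolecular SNAr of the C2 alkoxide on a fluoroarene. The C2–O bond is not touched, so the open-chain configuration passes into the ring. The gain is an acyclic α-alkoxy-β-hydroxy ketone in which both stereocentres and all oxygens are already differentiated. The demands are three:
- the closure must outrun retro-aldol cleavage and dehydration of the same alkoxide;
- the 4'-oxygen must stay protected so that C2 is the fixed centre under base;
- 13 must be the anti diastereomer (2R,3R), with the two oxygens on opposite faces of the extended C1–C2–C3–aryl chain.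

A closure with retention turns anti into 2,3-trans and syn into 2,3-cis, so a syn label for this adduct would be a mislabel.

**13 back to 7, 10 and 11.** The bonds cut are C2–C3 and C3–O (target numbering). This is the aldol retron, with the C3 oxygen delivered by 11 already as an ether, so the two secondary oxygens are never free together. The gain is the largest of the route: three achiral pieces, full convergence, both stereocentres and two skeletal bonds in one step. The demands are that trapping of the ylide by 10 beats the proton shift to the O–H insertion product, that a chiral acid controls both faces, and that the group ortho to the carbonyl in 7 is inert to the carbene, which fluorine is.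

**7 back to 5 (through 6).** The bond cut is the C–N bond of the diazo carbon. A methyl ketone is chosen as precursor instead of an acid chloride so that neither HCl (a threat to the acetal) nor diazomethane is needed. The gain is a stable, easily purified ketone. The demand is a temporary activation as the trifluoroacetyl derivative 6, which must be used before its enolate can displace the ortho fluorine.

**5 back to 3 and 4, then 3 to 2 to 1.** The bonds cut are the aryl C5–CH2 bond (cross-coupling), the O–acetal bond and the C5–Br bond. The bromine marks the position ortho to the hydroxyl and para to fluorine, and cross-coupling converts that regiochemistry into the prenyl group. The gain is a commercial fluorohydroxyacetophenone. The demands are bromination at C5 and not at C3, and coupling at the unsubstituted terminus of the allyl unit of 4.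

**10 back to 9 and 4, then 9 to 8.** The same two cuts (aryl–CH2, O–acetal) on ring B lead to a commercial bromohydroxybenzaldehyde, with the same demand for linear coupling. Reagent 4 serves both rings.

## Other disconnections considered

**Alternative 1:** The cut runs through ring A, at C5–C6 and C4a–C8a, so ring A is grown from the acyclic ynone A1, (4R,5R)-4-(tert-butyldimethylsilyloxy)-5-[(1E,3Z)-3-(tert-butyldimethylsilyloxy)-7-methylocta-1,3,6-trienyloxy]-5-[4-(methoxymethoxy)-3-(3-methylbut-2-enyl)phenyl]pent-1-yn-3-one, in which O1 tethers a 1-alkoxy-3-siloxydiene to the alkyne. Forward, warming A1 should bring about an intramolecular Diels–Alder reaction that closes rings A and C together, and DDQ in the same flask should dehydrogenate the cyclohexa-1,4-diene to the arene A2, the 3,7-bis-silyl 4'-methoxymethyl ether of the target.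
- In its favour: the ring A pattern (oxygen at C7, prenyl at C6, hydrogen at C5 and C8) is written into the diene, so ring A needs no bromination and no tin reagent. Ring C closes under neutral thermal conditions where no alkoxide can fragment; on this point it is better than the chosen plan.
- Against it: the cycloaddition creates neither stereocentre, so C2 and C3 would need a separate asymmetric reaction and would then be carried through an α-siloxy ynone with an acidic C3–H and a β-alkoxy leaving group. The dienyl ether of a secondary benzylic alcohol has no short, reliable preparation. The primary adduct holds O1 on an sp3 carbon next to hydrogen, so aromatisation by loss of the O1–C8a bond, which would reopen ring C, competes with dehydrogenation.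
- Comparison: structurally the alternative solves the ring A regiochemistry and leaves the stereochemical core open, the chosen plan the reverse. Mechanistically a thermal pericyclic step depends less on a catalyst than a carbene/ylide cascade. The oxidant meets the two prenyl groups just as in step 9 of the chosen plan (equal). In step count the alternative is clearly longer.

**Alternative 2:** The cut is O1–C2 and C3–C4. Ring C is assembled from salicylaldehyde A3, 2-hydroxy-4-(methoxymethoxy)-5-(3-methylbut-2-enyl)benzaldehyde (ring A, O1, C4), and enol acetate A4, (E)-2-[4-(methoxymethoxy)-3-(3-methylbut-2-enyl)phenyl]ethenyl acetate (C2, C3, ring B). Forward, trimethyl orthoformate and a chiral phosphoric acid should convert A3 into a 4-methoxy ortho-quinone methide paired with the phosphate, which adds A4 in a hetero-Diels–Alder reaction to give the 2,3-trans chroman A5 as a pair of C4 epimers.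
- In its favour: ring C and both stereocentres come from one convergent, acid-catalysed step, and the E geometry of A4 is translated into the trans relationship by a suprafacial addition. No base-sensitive aldol is handled. Closing ring C in the key step itself is an advantage over the chosen plan, which needs a separate SNAr.
- Against it: C4 arrives as a methyl ether and not as the ketone. Hydrolysis of a benzylic ether and oxidation of the alcohol must follow, beside two prenyl groups and a C3 acetate that can migrate or eliminate to the flav-3-ene. The enol acetate is a weak 2π partner polarised in opposite senses by acetoxy and aryl, so rate, regiochemistry and facial control are all open. A4 must be made with defined geometry from an enolisable arylacetaldehyde.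
- Comparison: both plans rely on a chiral phosphoric acid for the absolute configuration (equal) and both are convergent. The chosen plan has C4 at the right oxidation level from the start. The alternative is expected to cost two or three steps more after A5.

**Alternative 3:** The cut is the acyl–aryl bond C4–C4a. The precursor is the N-methoxy-N-methyl amide A6, (2R,3R)-3-[2-bromo-5-(methoxymethoxy)-4-(3-methylbut-2-enyl)phenoxy]-2-(tert-butyldimethylsilyloxy)-N-methoxy-3-[4-(methoxymethoxy)-3-(3-methylbut-2-enyl)phenyl]-N-methylpropanamide. Bromine–lithium exchange with t-BuLi at −100 °C should give the C4a aryllithium, which adds to the amide carbonyl and, through the chelated tetrahedral intermediate, stops at ketone A7, the 3-O-silyl 7,4'-bis(methoxymethyl) ether of the target.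
- In its favour: the closure is regiochemically unambiguous and creates no stereocentre, so C2 and C3 can come from well-tried chemistry (asymmetric dihydroxylation of a cinnamate, then etherification of the benzylic hydroxyl with inversion, which turns the syn diol into the anti array). No aldol-type intermediate meets base. A7 needs one acidic operation to lose silyl and acetal groups, which is one step shorter than the chosen endgame and free of oxidant, a real advantage.
- Against it: O1–C2 must be made at a 4-alkoxybenzylic stereocentre, where Mitsunobu substitution drifts toward SN1 and erodes the configuration. The C3–H next to the amide is exposed to t-BuLi and to the aryllithium. Cryogenic t-BuLi is the least safe reagent of the four plans. The ring A bromophenol raises the same bromination and prenylation questions as the chosen plan (equal).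
- Comparison: structurally the stereocentres are set early and carried through six or more steps, whereas the chosen plan creates both together with C2–C3 in the convergent step. Mechanistically a stoichiometric organolithium step of well-understood course replaces a delicate catalytic three-component reaction. The longest linear sequence is expected to be about three steps longer.

Key step: step 7

Assumption: the sense of asymmetric induction of the phosphoric acid in step 7 cannot be predicted with confidence for this substrate set; the enantiomer that gives the (2R,3R) adduct is meant, and the first run would show which one that is.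

## Steps

Step 1
Reactants: 1 1-(2-fluoro-4-hydroxyphenyl)ethanone
Product: 2 1-(5-bromo-2-fluoro-4-hydroxyphenyl)ethanone
Conditions: NBS (1.0 equiv), MeCN, 0 °C to rt
Reagents that add atoms: N-bromosuccinimide, O=C1CCC(=O)N1Br
Why: Electrophilic aromatic bromination: the hydroxyl directs ortho, and of the two ortho positions C5 (para to fluorine, flanked by hydrogen) is favoured over C3, which is squeezed between fluorine and hydroxyl; the acetyl group is meta to both and does not discriminate. One equivalent of NBS at low temperature should limit dibromination and leave the methyl ketone untouched.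

Step 2
Reactants: 2 1-(5-bromo-2-fluoro-4-hydroxyphenyl)ethanone
Product: 3 1-[5-bromo-2-fluoro-4-(methoxymethoxy)phenyl]ethanone
Conditions: MOMCl, i-Pr2NEt, CH2Cl2, 0 °C to rt
Reagents that add atoms: chloromethyl methyl ether, COCCl
Why: O-Alkylation of the acidic phenol (para acyl, ortho bromo) with the chloromethyl ether and a hindered amine gives the methoxymethyl acetal; this group is stable to zerovalent palladium, amide bases, the carbene step, carbonate bases and DDQ and leaves in dilute acid at the end.

Step 3
Reactants: 3 1-[5-bromo-2-fluoro-4-(methoxymethoxy)phenyl]ethanone; 4 tributyl(3-methylbut-2-enyl)stannane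
Product: 5 1-[2-fluoro-4-(methoxymethoxy)-5-(3-methylbut-2-enyl)phenyl]ethanone
Conditions: Pd(PPh3)4 (5 mol%), DMF, 90 °C
Reagents that add atoms: none
Why: Stille coupling: oxidative addition of zerovalent palladium into the C–Br bond, transmetalation of the allylic stannane and reductive elimination at the unsubstituted allyl terminus place the prenyl group exactly at C5; the linear isomer is expected because the aryl group is delivered to the less hindered end of the allylpalladium intermediate. Ketone, aryl fluoride and acetal are inert under these neutral conditions.

Step 4
Reactants: 5 1-[2-fluoro-4-(methoxymethoxy)-5-(3-methylbut-2-enyl)phenyl]ethanone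
Product: 7 2-diazo-1-[2-fluoro-4-(methoxymethoxy)-5-(3-methylbut-2-enyl)phenyl]ethanone, via trifluoroacetyl diketone 6 (not isolated)
Conditions: LiN(SiMe3)2, THF, −78 °C, then CF3CO2CH2CF3; cold 1 M HCl work-up; crude 6, 4-AcNHC6H4SO2N3, Et3N, H2O (1 equiv), MeCN, rt
Reagents that add atoms: 2,2,2-trifluoroethyl trifluoroacetate, FC(F)(F)COC(=O)C(F)(F)F (trifluoroacetyl group of 6, lost again); 4-acetamidobenzenesulfonyl azide, CC(=O)Nc1ccc(cc1)S(=O)(=O)N=[N+]=[N-] (the two diazo nitrogens of 7)
Why: Deacylative (Regitz-type) diazo transfer: the lithium enolate undergoes Claisen acylation to 6, whose enolate adds to the sulfonyl azide, and the triazoline fragments with loss of the trifluoroacetyl group as the N-acylsulfonamide to leave the diazoketone. Neither an acid chloride (HCl would threaten the acetal) nor diazomethane is needed, the acetamido-substituted azide is a shelf-stable transfer reagent, and 6 is used at once so that its enolate has no time to displace the ortho fluorine.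

Step 5
Reactants: 8 3-bromo-4-hydroxybenzaldehyde
Product: 9 3-bromo-4-(methoxymethoxy)benzaldehyde
Conditions: MOMCl, i-Pr2NEt, CH2Cl2, 0 °C to rt
Reagents that add atoms: chloromethyl methyl ether, COCCl
Why: O-Alkylation of the acidic phenol as in step 2; the acetal keeps the 4-oxygen masked and base-stable until the last step.

Step 6
Reactants: 9 3-bromo-4-(methoxymethoxy)benzaldehyde; 4 tributyl(3-methylbut-2-enyl)stannane
Product: 10 4-(methoxymethoxy)-3-(3-methylbut-2-enyl)benzaldehyde
Conditions: Pd(PPh3)4 (5 mol%), DMF, 90 °C
Reagents that add atoms: none
Why: Stille coupling as in step 3; the formyl group makes the ring electron-poorer and assists oxidative addition, and the aldehyde is inert to the neutral tin reagent.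

Step 7
Reactants: 7 2-diazo-1-[2-fluoro-4-(methoxymethoxy)-5-(3-methylbut-2-enyl)phenyl]ethanone; 10 4-(methoxymethoxy)-3-(3-methylbut-2-enyl)benzaldehyde; 11 4-methoxybenzyl alcohol
Product: 13 (2R,3R)-1-[2-fluoro-4-(methoxymethoxy)-5-(3-methylbut-2-enyl)phenyl]-3-hydroxy-2-[(4-methoxyphenyl)methoxy]-3-[4-(methoxymethoxy)-3-(3-methylbut-2-enyl)phenyl]propan-1-one (anti), via oxonium ylide 12 (not isolated)
Conditions: Rh2(OAc)4 (2 mol%), 3,3'-bis(2,4,6-triisopropylphenyl)-1,1'-binaphthyl-2,2'-diyl hydrogen phosphate (10 mol%, of the handedness that gives 13), 4 Å MS, CH2Cl2, −20 °C; 7 added over 2 h to 10 (2.0 equiv) and 11 (1.2 equiv)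
Reagents that add atoms: none
Why: Rh2(OAc)4 expels nitrogen from 7 to give the rhodium carbene, whose electrophilic carbon is attacked by the hydroxyl oxygen of 11; this makes the C3–O bond (target numbering) and gives the protic oxonium ylide 12, in equilibrium with its rhodium-bound form and the derived enol. Before the 1,2-proton shift that would end in plain O–H insertion, the carbanionic carbon of 12 adds to the carbonyl carbon of 10, which is hydrogen-bonded to the P–OH of the phosphoric acid while the phosphoryl oxygen holds the O–H of the ylide, so the C2–C3 bond forms inside one chiral, doubly hydrogen-bonded assembly and proton transfer then releases 13. The closest known reaction type is the three-component aldol-type trapping of alcohol-derived oxonium ylides from diazo carbonyl compounds by aryl aldehydes under dirhodium/chiral acid co-catalysis. No ring is closed. The centre at the ether carbon (C3 of the target) is controlled by the face of the ylide that the acid leaves open and the carbinol centre (C2 of the target) by the face of the bound aldehyde, both through the 3,3'-aryl groups of the acid; the anti relationship is the one expected from an open, acid-bridged transition state in which the aroyl group and the aldehyde aryl group avoid each other. The selectivity that matters most is trapping against proton shift: slow addition of 7 keeps the ylide concentration low, 10 is present in excess, the low temperature slows the proton shift, and the para-alkoxy aroyl group makes the ylide carbon strongly nucleophilic. The ortho fluorine has no lone pair basic enough to capture the carbene (an ortho ether oxygen would), and the prenyl alkenes are less nucleophilic than the alcohol and cannot reach the carbene intramolecularly, so ylide formation with 11 should dominate. Only the anti (2R,3R) adduct leads to the 2,3-trans ring after a closure with retention, so it is separated from any syn isomer at this stage; to label this adduct syn would be wrong.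

Step 8
Reactants: 13 (2R,3R)-1-[2-fluoro-4-(methoxymethoxy)-5-(3-methylbut-2-enyl)phenyl]-3-hydroxy-2-[(4-methoxyphenyl)methoxy]-3-[4-(methoxymethoxy)-3-(3-methylbut-2-enyl)phenyl]propan-1-one
Product: 14 (2R,3R)-3-[(4-methoxyphenyl)methoxy]-7-(methoxymethoxy)-2-[4-(methoxymethoxy)-3-(3-methylbut-2-enyl)phenyl]-6-(3-methylbut-2-enyl)-2,3-dihydro-4H-chromen-4-one
Conditions: Cs2CO3 (1.5 equiv), DMF, 0 °C to rt
Reagents that add atoms: none
Why: Intramolecular SNAr (addition–elimination through a Meisenheimer-type adduct stabilised by the ortho carbonyl): the alkoxide of the carbinol oxygen attacks the fluorine-bearing carbon and closes the six-membered ring C by forming O1–C8a. The C–O bond at the carbinol stereocentre is not broken, so its configuration is retained and the anti open chain becomes the 2,3-trans ring, which is also the thermodynamically preferred arrangement at the enolisable C3. A mild carbonate base, low temperature and the base-stable acetal on the 4'-oxygen are chosen to keep retro-aldol cleavage and quinone-methide formation in check.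

Step 9
Reactants: 14 (2R,3R)-3-[(4-methoxyphenyl)methoxy]-7-(methoxymethoxy)-2-[4-(methoxymethoxy)-3-(3-methylbut-2-enyl)phenyl]-6-(3-methylbut-2-enyl)-2,3-dihydro-4H-chromen-4-one
Product: 15 (2R,3R)-3-hydroxy-7-(methoxymethoxy)-2-[4-(methoxymethoxy)-3-(3-methylbut-2-enyl)phenyl]-6-(3-methylbut-2-enyl)-2,3-dihydro-4H-chromen-4-one
Conditions: DDQ (1.3 equiv), CH2Cl2/aq pH 7 phosphate buffer (10:1), 0 °C
Reagents that add atoms: none
Why: Oxidative cleavage of the 4-methoxybenzyl ether: DDQ removes a benzylic hydride from the electron-rich benzyl group through a charge-transfer complex, and water hydrolyses the oxocarbenium ion to the free C3 hydroxyl and 4-methoxybenzaldehyde. Both phenols are still capped, so the prenylarenes should not compete at 0 °C in the buffered two-phase medium, and the stereocentres are not involved.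

Step 10
Reactants: 15 (2R,3R)-3-hydroxy-7-(methoxymethoxy)-2-[4-(methoxymethoxy)-3-(3-methylbut-2-enyl)phenyl]-6-(3-methylbut-2-enyl)-2,3-dihydro-4H-chromen-4-one
Product: 16 lespeflorin B1, (2R,3R)-3,7-dihydroxy-2-[4-hydroxy-3-(3-methylbut-2-enyl)phenyl]-6-(3-methylbut-2-enyl)-2,3-dihydro-4H-chromen-4-one
Conditions: aq HCl (3 M)/MeOH (1:5), 40 °C
Reagents that add atoms: none
Why: Acid-catalysed acetal cleavage (methanolysis) of the two aryl methoxymethyl ethers frees the 7- and 4'-hydroxyl groups; dilute acid at moderate temperature is chosen so that the prenyl alkenes are neither hydrated nor cyclised onto the new phenols. Under acid C3 does not enolise appreciably, and any C2 equilibration through the 4'-hydroxy quinone methide can only favour the trans isomer, so the (2R,3R) configuration should be preserved.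

## Compound list

1 | 1-(2-fluoro-4-hydroxyphenyl)ethanone | CC(=O)c1ccc(O)cc1F | starting material
2 | 1-(5-bromo-2-fluoro-4-hydroxyphenyl)ethanone | CC(=O)c1cc(Br)c(O)cc1F | intermediate
3 | 1-[5-bromo-2-fluoro-4-(methoxymethoxy)phenyl]ethanone | CC(=O)c1cc(Br)c(OCOC)cc1F | intermediate
4 | tributyl(3-methylbut-2-enyl)stannane | CCCC[Sn](CCCC)(CCCC)CC=C(C)C | starting material
5 | 1-[2-fluoro-4-(methoxymethoxy)-5-(3-methylbut-2-enyl)phenyl]ethanone | CC(=O)c1cc(CC=C(C)C)c(OCOC)cc1F | intermediate
6 | 4,4,4-trifluoro-1-[2-fluoro-4-(methoxymethoxy)-5-(3-methylbut-2-enyl)phenyl]butane-1,3-dione (trifluoroacetyl diketone, not isolated) | O=C(CC(=O)C(F)(F)F)c1cc(CC=C(C)C)c(OCOC)cc1F | intermediate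
7 | 2-diazo-1-[2-fluoro-4-(methoxymethoxy)-5-(3-methylbut-2-enyl)phenyl]ethanone | [N-]=[N+]=CC(=O)c1cc(CC=C(C)C)c(OCOC)cc1F | intermediate
8 | 3-bromo-4-hydroxybenzaldehyde | O=Cc1ccc(O)c(Br)c1 | starting material
9 | 3-bromo-4-(methoxymethoxy)benzaldehyde | COCOc1ccc(C=O)cc1Br | intermediate
10 | 4-(methoxymethoxy)-3-(3-methylbut-2-enyl)benzaldehyde | COCOc1ccc(C=O)cc1CC=C(C)C | intermediate
11 | 4-methoxybenzyl alcohol | COc1ccc(CO)cc1 | starting material
12 | protic oxonium ylide from the carbene of 7 and 11 (aroyl–CH(−)–O(+)(H)–CH2C6H4OMe zwitterion, not isolated) | COCOc1cc(F)c(cc1CC=C(C)C)C(=O)[CH-][OH+]Cc1ccc(OC)cc1 | intermediate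
13 | (2R,3R)-1-[2-fluoro-4-(methoxymethoxy)-5-(3-methylbut-2-enyl)phenyl]-3-hydroxy-2-[(4-methoxyphenyl)methoxy]-3-[4-(methoxymethoxy)-3-(3-methylbut-2-enyl)phenyl]propan-1-one (anti) | COCOc1ccc(cc1CC=C(C)C)[C@@H](O)[C@@H](OCc1ccc(OC)cc1)C(=O)c1cc(CC=C(C)C)c(OCOC)cc1F | intermediate
14 | (2R,3R)-3-[(4-methoxyphenyl)methoxy]-7-(methoxymethoxy)-2-[4-(methoxymethoxy)-3-(3-methylbut-2-enyl)phenyl]-6-(3-methylbut-2-enyl)-2,3-dihydro-4H-chromen-4-one (2,3-trans) | COCOc1ccc(cc1CC=C(C)C)[C@H]1Oc2cc(OCOC)c(CC=C(C)C)cc2C(=O)[C@@H]1OCc1ccc(OC)cc1 | intermediate
15 | (2R,3R)-3-hydroxy-7-(methoxymethoxy)-2-[4-(methoxymethoxy)-3-(3-methylbut-2-enyl)phenyl]-6-(3-methylbut-2-enyl)-2,3-dihydro-4H-chromen-4-one | COCOc1ccc(cc1CC=C(C)C)[C@H]1Oc2cc(OCOC)c(CC=C(C)C)cc2C(=O)[C@@H]1O | intermediate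
16 | lespeflorin B1, (2R,3R)-3,7-dihydroxy-2-[4-hydroxy-3-(3-methylbut-2-enyl)phenyl]-6-(3-methylbut-2-enyl)-2,3-dihydro-4H-chromen-4-one | CC(C)=CCc1cc([C@H]2Oc3cc(O)c(CC=C(C)C)cc3C(=O)[C@@H]2O)ccc1O | target

## Step count and least certain steps

Total step count: 10. Longest linear sequence: 8 steps (steps 1 to 4 and 7 to 10); the ring B branch (steps 5 and 6) joins at step 7.

**Step 7 (key step).** The most likely failure is that the oxonium ylide undergoes its 1,2-proton shift before it is trapped, because the 4-alkoxy-substituted aldehyde is a slow electrophile, so the reaction drains into simple O–H insertion. The second risk is insufficient discrimination by the acid between the anti and syn modes of addition and between the two faces. The fallback gives up the three-component assembly, sets out from 5 and 10 and comes back to the route at 15. Ketone 5 is converted into its chiral boron enolate with B-chlorodiisopinocampheylborane (the enantiomer that delivers the S carbinol) and Et3N in Et2O at −78 °C and added to 10 (asymmetric boron acetate aldol, oxidative work-up with H2O2 at pH 7) to give the (3S)-β-hydroxy ketone F1. Intramolecular SNAr (Cs2CO3, DMF) then closes ring C to the (2S)-flavanone F2, whose enantiomeric purity can be raised by crystallisation. The potassium enolate of F2 (KN(SiMe3)2, THF, −78 °C) is hydroxylated with 2-(phenylsulfonyl)-3-phenyloxaziridine on the face opposite the C2 aryl group, which should give 15 directly. This sequence is one step shorter on paper than the main route, but its enantiocontrol rests on a stoichiometric chiral borane whose selectivity with methyl ketones is modest.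

**Step 8.** The alkoxide that must attack the fluoroarene is also an aldolate. Retro-aldol cleavage and re-addition, dehydration through the C2 enolate of the open chain, and E1cB ring opening of the closed product would all erase the carbinol centre that anchors the configuration under base. The fallback replaces the alkoxide-on-arene closure by the acid-mediated attack of a ring A phenol on the benzylic carbon; it sets out from 5 and 10 and comes back at 16.
- The fluorine of 5 is exchanged for hydroxyl by SNAr with a hydroxide surrogate (acetohydroxamic acid, K2CO3, DMSO, 80 °C) to give the 2-hydroxy ketone F3.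
- MOMCl and NaH in DMF give the bis-acetal F4.
- Claisen–Schmidt condensation with 10 (KOH, EtOH) gives the (E)-chalcone F5.
- Juliá–Colonna epoxidation (poly-L-leucine or its antipode, whichever delivers the αR epoxide, urea–H2O2, DBU, THF) gives the (2R,3S)-epoxy ketone F6.
- Aqueous HCl in MeOH removes the three acetals, and the freed ring A phenol opens the epoxide at the benzylic carbon to give 16. C3 comes from the untouched epoxide carbon, and C2 settles trans under thermodynamic control.

**Step 9.** DDQ may not stop at the benzyl ether: hydride abstraction at the doubly activated aryl–CH2–CH= positions of the prenyl groups or oxidation of the alkoxy-substituted rings would consume material. The fallback replaces oxidation by a different bond-breaking principle; it sets out from 14 and comes back at 15 without any new compound. MgBr2·OEt2 and Me2S in CH2Cl2 at rt are used: the C4 carbonyl oxygen and the C3 ether oxygen chelate magnesium, which activates the benzylic C–O bond for SN2-type attack by the sulfide, so no oxidant meets the prenylarenes. Partial loss of an aryl acetal under these conditions would be harmless because step 10 removes both.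

**Step 3.** Transmetalation of the allylic stannane with allylic transposition would lead to coupling at the tertiary terminus (branched 1,1-dimethylallyl isomer), and slow oxidative addition next to the acetal oxygen could favour protodebromination. The fallback reverses the polarity of the coupling; it sets out from 3 and comes back at 5. Miyaura borylation (bis(pinacolato)diboron, PdCl2(dppf) with dppf = 1,1'-bis(diphenylphosphino)ferrocene, KOAc, dioxane, 80 °C) gives the aryl pinacol boronate F7. Suzuki–Miyaura allylation with 1-bromo-3-methylbut-2-ene (Pd(PPh3)4, K2CO3, toluene/H2O, 60 °C) then delivers the aryl group to the unhindered terminus of the π-allylpalladium intermediate.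

## Further compounds

F1 | step 7 | (3S)-1-[2-fluoro-4-(methoxymethoxy)-5-(3-methylbut-2-enyl)phenyl]-3-hydroxy-3-[4-(methoxymethoxy)-3-(3-methylbut-2-enyl)phenyl]propan-1-one | COCOc1ccc(cc1CC=C(C)C)[C@@H](O)CC(=O)c1cc(CC=C(C)C)c(OCOC)cc1F
F2 | step 7 | (2S)-7-(methoxymethoxy)-2-[4-(methoxymethoxy)-3-(3-methylbut-2-enyl)phenyl]-6-(3-methylbut-2-enyl)-2,3-dihydro-4H-chromen-4-one | COCOc1ccc(cc1CC=C(C)C)[C@H]1Oc2cc(OCOC)c(CC=C(C)C)cc2C(=O)C1
F3 | step 8 | 1-[2-hydroxy-4-(methoxymethoxy)-5-(3-methylbut-2-enyl)phenyl]ethanone | CC(=O)c1cc(CC=C(C)C)c(OCOC)cc1O
F4 | step 8 | 1-[2,4-bis(methoxymethoxy)-5-(3-methylbut-2-enyl)phenyl]ethanone | CC(=O)c1cc(CC=C(C)C)c(OCOC)cc1OCOC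
F5 | step 8 | (E)-1-[2,4-bis(methoxymethoxy)-5-(3-methylbut-2-enyl)phenyl]-3-[4-(methoxymethoxy)-3-(3-methylbut-2-enyl)phenyl]prop-2-en-1-one | COCOc1ccc(/C=C/C(=O)c2cc(CC=C(C)C)c(OCOC)cc2OCOC)cc1CC=C(C)C
F6 | step 8 | [2,4-bis(methoxymethoxy)-5-(3-methylbut-2-enyl)phenyl][(2R,3S)-3-[4-(methoxymethoxy)-3-(3-methylbut-2-enyl)phenyl]oxiran-2-yl]methanone | COCOc1cc(OCOC)c(cc1CC=C(C)C)C(=O)[C@@H]2O[C@H]2c3ccc(OCOC)c(CC=C(C)C)c3
F0 | step 9 | none | none
F7 | step 3 | 1-[2-fluoro-4-(methoxymethoxy)-5-(4,4,5,5-tetramethyl-1,3,2-dioxaborolan-2-yl)phenyl]ethanone | CC(=O)c1cc(B2OC(C)(C)C(C)(C)O2)c(OCOC)cc1F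
A1 | alternative 1 | (4R,5R)-4-(tert-butyldimethylsilyloxy)-5-[(1E,3Z)-3-(tert-butyldimethylsilyloxy)-7-methylocta-1,3,6-trienyloxy]-5-[4-(methoxymethoxy)-3-(3-methylbut-2-enyl)phenyl]pent-1-yn-3-one | C#CC(=O)[C@H](O[Si](C)(C)C(C)(C)C)[C@H](O/C=C/C(O[Si](C)(C)C(C)(C)C)=C/CC=C(C)C)c1ccc(OCOC)c(CC=C(C)C)c1
A2 | alternative 1 | (2R,3R)-3,7-bis(tert-butyldimethylsilyloxy)-2-[4-(methoxymethoxy)-3-(3-methylbut-2-enyl)phenyl]-6-(3-methylbut-2-enyl)-2,3-dihydro-4H-chromen-4-one | COCOc1ccc(cc1CC=C(C)C)[C@H]1Oc2cc(O[Si](C)(C)C(C)(C)C)c(CC=C(C)C)cc2C(=O)[C@@H]1O[Si](C)(C)C(C)(C)C
A3 | alternative 2 | 2-hydroxy-4-(methoxymethoxy)-5-(3-methylbut-2-enyl)benzaldehyde | O=Cc1cc(CC=C(C)C)c(OCOC)cc1O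
A4 | alternative 2 | (E)-2-[4-(methoxymethoxy)-3-(3-methylbut-2-enyl)phenyl]ethenyl acetate | CC(=O)O/C=C/c1ccc(OCOC)c(CC=C(C)C)c1
A5 | alternative 2 | (2R,3S)-4-methoxy-7-(methoxymethoxy)-2-[4-(methoxymethoxy)-3-(3-methylbut-2-enyl)phenyl]-6-(3-methylbut-2-enyl)-3,4-dihydro-2H-chromen-3-yl acetate (2,3-trans, both C4 epimers) | COCOc1ccc(cc1CC=C(C)C)[C@H]1Oc2cc(OCOC)c(CC=C(C)C)cc2C(OC)[C@@H]1OC(C)=O
A6 | alternative 3 | (2R,3R)-3-[2-bromo-5-(methoxymethoxy)-4-(3-methylbut-2-enyl)phenoxy]-2-(tert-butyldimethylsilyloxy)-N-methoxy-3-[4-(methoxymethoxy)-3-(3-methylbut-2-enyl)phenyl]-N-methylpropanamide | CON(C)C(=O)[C@H](O[Si](C)(C)C(C)(C)C)[C@H](Oc1cc(OCOC)c(CC=C(C)C)cc1Br)c1ccc(OCOC)c(CC=C(C)C)c1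
A7 | alternative 3 | (2R,3R)-3-(tert-butyldimethylsilyloxy)-7-(methoxymethoxy)-2-[4-(methoxymethoxy)-3-(3-methylbut-2-enyl)phenyl]-6-(3-methylbut-2-enyl)-2,3-dihydro-4H-chromen-4-one | COCOc1ccc(cc1CC=C(C)C)[C@H]1Oc2cc(OCOC)c(CC=C(C)C)cc2C(=O)[C@@H]1O[Si](C)(C)C(C)(C)C
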